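**Plan**

1. Numbering and feature: ring A = C1 (quaternary, CH3), C2 (carbinol), C3, C4 (isopropyl carbinol), C5; ring B = C1, C5, C6 (ester), C7, C8 (CH3), C9, C10 (ester), alkene C8=C9; α is the face of the C1 methyl, β the other face. C10 is an allylic carbinol bonded to the quaternary C1, so its aldehyde has no α-hydrogen and ring B can be closed by adding a C9 alkenylmetal to it.
2. Cuts: the two angelate C–O bonds; C9–C10 (ring B); C6–C7 (dithiane carbanion plus Z-iodoallyl bromide); C4–isopropyl; C5–C6 and C1–C10 (1,4-addition/hydroxymethylation on a 2-methyl-4-silyloxycyclopentenone).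
3. Forward: ring A is bought as (R)-4-silyloxycyclopentenone and substituted first (C1 methyl, C5/C1, C2, the C7–C9 chain, C4); the C6 angelate is put on the open-chain aldehyde, ring B closes in step 18, and the C10 angelate and PMB removal finish.
4. Stereochemistry: the purchased C4–OSi centre sends the C5 substituent α; C5 sends CH2OH β at C1; the CH2OH delivers hydride to C2 (2α-OH); the C5 substituent sends isopropyl β at C4; C6 comes from an oxazaborolidine-catalysed reduction; C10 from the ring closure; the Z-iodoalkene from anti-carbomagnesiation; the angelate geometry from angelic acid.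

Key step: step 18

**Route**

Step 1
Reactants: 1 (R)-4-(tert-butyldimethylsilyloxy)cyclopent-2-en-1-one
Product: 2 (R)-4-(tert-butyldimethylsilyloxy)-2-iodocyclopent-2-en-1-one
Conditions: I2, pyridine, CH2Cl2, 0 °C to rt
Reagents that add atoms: iodine, [I][I]
Why: Pyridine adds reversibly to the enone β-carbon, the enolate is iodinated and pyridine is expelled (α-iodination of an enone by addition–elimination), which leaves the C4 stereocentre untouched.

Step 2
Reactants: 2 (R)-4-(tert-butyldimethylsilyloxy)-2-iodocyclopent-2-en-1-one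
Product: 3 (R)-4-(tert-butyldimethylsilyloxy)-2-methylcyclopent-2-en-1-one
Conditions: SnMe4, PdCl2(PhCN)2 (5 mol %), AsPh3, CuI, NMP, 60 °C
Reagents that add atoms: tetramethylstannane, C[Sn](C)(C)C
Why: Stille coupling of the α-iodoenone (oxidative addition at C–I, copper-assisted methyl transfer, reductive elimination) installs the future C1 methyl under neutral conditions that do not eliminate the β-silyloxy group.

Step 3
Reactants: 3 (R)-4-(tert-butyldimethylsilyloxy)-2-methylcyclopent-2-en-1-one; 4 1,3-dithiane
Product: 7 1β-(hydroxymethyl)-1α-methyl-5α-(1,3-dithian-2-yl)-4β-(tert-butyldimethylsilyloxy)cyclopentan-2-one (target locants), via 2-lithio-1,3-dithiane 5 (not isolated), via lithium enolate 6 (not isolated)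
Conditions: 4, n-BuLi, THF, −30 °C; HMPA, −78 °C; 3; then CH2O (gas, from cracked paraformaldehyde), −78 °C; pH 7 buffer
Reagents that add atoms: formaldehyde, C=O
Why: With HMPA the ion-pair-separated lithiodithiane adds 1,4 to the enone anti to the C4 silyloxy group (sets C5, dithianyl α), and the regiodefined enolate is hydroxymethylated by formaldehyde anti to the new C5 substituent (sets the quaternary C1, CH2OH β) in a Michael addition–aldol sequence.

Step 4
Reactants: 7 hydroxymethyl ketone
Product: 8 1β-(hydroxymethyl)-1α-methyl-5α-(1,3-dithian-2-yl)-4β-(tert-butyldimethylsilyloxy)cyclopentan-2α-ol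
Conditions: Me4NBH(OAc)3, MeCN/AcOH (1:1), −30 °C
Reagents that add atoms: none
Why: Evans–Saksena reduction, in which the β-oriented C10 hydroxyl binds boron and delivers hydride intramolecularly to the β face of the C2 ketone, should give the 2α-alcohol (anti 1,3-diol).

Step 5
Reactants: 8 diol
Product: 9 O2,O10-(4-methoxybenzylidene) acetal of the diol (trans-fused 1,3-dioxane; aryl equatorial; acetal H cis to H-2)
Conditions: 4-MeOC6H4CH(OMe)2, pyridinium p-toluenesulfonate (cat.), CH2Cl2, rt
Reagents that add atoms: 4-methoxybenzaldehyde dimethyl acetal, COc1ccc(cc1)C(OC)OC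
Why: Acid-catalysed transacetalisation ties the 1,3-diol into a six-membered acetal with the aryl group equatorial (thermodynamic control), which masks both hydroxyls for the carbanion step and prepares their later differentiation.

Step 6
Reactants: 10 propargyl alcohol
Product: 12 (Z)-3-iodo-2-methylprop-2-en-1-ol, via alkenylmagnesium alkoxide 11 (not isolated)
Conditions: MeMgBr (2.5 equiv), CuI (10 mol %), THF, −10 °C to rt; then I2, −10 °C
Reagents that add atoms: methylmagnesium bromide, C[Mg]Br; iodine, [I][I]
Why: Copper-catalysed carbomagnesiation of the propargylic alkoxide is an anti addition (methyl to the internal carbon, magnesium held at the terminal carbon by the alkoxide), and iodinolysis with retention gives the Z iodoalkene.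

Step 7
Reactants: 12 (Z)-3-iodo-2-methylprop-2-en-1-ol
Product: 13 (Z)-3-bromo-1-iodo-2-methylprop-1-ene
Conditions: CBr4, PPh3, CH2Cl2, 0 °C
Reagents that add atoms: carbon tetrabromide, BrC(Br)(Br)Br
Why: The Appel reaction converts the primary allylic alcohol into the bromide by SN2 displacement of an alkoxyphosphonium ion without touching the alkenyl iodide geometry.

Step 8
Reactants: 9 acetal; 13 (Z)-3-bromo-1-iodo-2-methylprop-1-ene
Product: 15 C6-alkylated dithiane acetal bearing the (Z)-3-iodo-2-methylprop-2-enyl group on the dithiane carbon (C7–C9 in place; 4β-OTBS), via lithiated dithiane 14 (not isolated)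
Conditions: t-BuLi, THF/HMPA (10:1), −78 °C; then 13, −78 to −40 °C
Reagents that add atoms: none
Why: Deprotonation of the 2-substituted 1,3-dithiane gives a sulfur-stabilised carbanion that is alkylated by the allylic bromide in an SN2 reaction (Corey–Seebach umpolung) to form C6–C7, the carbanion being too stabilised to exchange with the alkenyl iodide.

Step 9
Reactants: 15 alkylated dithiane
Product: 16 4β-alcohol (silyl group removed)
Conditions: Bu4NF, THF, rt
Reagents that add atoms: none
Why: Fluoride cleaves the only silyl ether (desilylation) while the acetal, the dithiane and the alkenyl iodide are inert.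

Step 10
Reactants: 16 4β-alcohol
Product: 17 C4 ketone (cyclopentan-4-one; 5α-substituent unchanged)
Conditions: SO3·pyridine, DMSO, iPr2NEt, CH2Cl2, 0 °C
Reagents that add atoms: none
Why: Parikh–Doering oxidation (activated DMSO) converts the secondary alcohol into the ketone without oxidising the dithiane sulfur atoms or the iodoalkene.

Step 11
Reactants: 17 C4 ketone; 18 isopropylmagnesium chloride
Product: 20 4α-hydroxy-4β-isopropyl tertiary alcohol, via isopropylcerium dichloride 19 (not isolated)
Conditions: CeCl3 (anhydrous), 18, THF, −78 °C; then 17, −78 °C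
Reagents that add atoms: none
Why: The organocerium reagent adds 1,2 to the enolisable ketone without enolisation or reduction and attacks the β face, opposite the bulky C5 substituent, the angular methyl and the C2 oxygen, which should give the 4α-hydroxy-4β-isopropyl centre.

Step 12
Reactants: 20 tertiary alcohol
Product: 21 C6 ketone (β-hydroxy ketone; dithiane removed)
Conditions: MeI, CaCO3, MeCN/H2O (9:1), 40 °C
Reagents that add atoms: water, O
Why: S-Methylation of the dithiane and hydrolysis of the sulfonium ion under carbonate buffering unmask the C6 ketone (dithiane hydrolysis) without acid that would open the acetal or base that would move the β,γ-double bond into conjugation.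

Step 13
Reactants: 21 C6 ketone
Product: 22 (6S)-alcohol (4α-OH; acetal intact)
Conditions: (R)-2-methyl-CBS-oxazaborolidine (0.5 equiv), catecholborane, toluene, −78 to −40 °C
Reagents that add atoms: none
Why: In the Corey–Bakshi–Shibata reduction the ketone binds the (R)-oxazaborolidine with the branched ring carbon C5 as the large and the C7 methylene as the small group, so hydride should be delivered to the face that gives the 6S alcohol, while catecholborane caps the C4 hydroxyl as a borate that carries no hydride.

Step 14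
Reactants: 22 (6S)-alcohol
Product: 23 triol with C10 primary alcohol and 2α-O-(4-methoxybenzyl) ether (4α-OH; 6S-OH)
Conditions: iBu2AlH (DIBAL-H), CH2Cl2, −78 to 0 °C; aq. sodium potassium tartrate
Reagents that add atoms: none
Why: In the reductive opening of the 4-methoxybenzylidene acetal, aluminium binds the less hindered primary oxygen and hydride cleaves that C–O bond, which leaves the PMB group on O2 and frees the C10 alcohol.

Step 15
Reactants: 23 triol
Product: 24 C10 aldehyde (2α-OPMB; 4α-OH; 6S-OH; Z-iodoalkene)
Conditions: TEMPO (2,2,6,6-tetramethylpiperidin-1-oxyl, 0.2 equiv), PhI(OAc)2, CH2Cl2, rt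
Reagents that add atoms: none
Why: Oxoammonium (TEMPO) oxidation is selective for the primary alcohol over the hindered secondary C6 and tertiary C4 alcohols, and the trans placement of C10 and C6 on ring A prevents lactol formation and over-oxidation.

Step 16
Reactants: 25 angelic acid
Product: 26 angelic 2,4,6-trichlorobenzoic anhydride
Conditions: 2,4,6-trichlorobenzoyl chloride, Et3N, toluene, rt; filtered from Et3N·HCl under argon and kept as a toluene solution
Reagents that add atoms: 2,4,6-trichlorobenzoyl chloride, O=C(Cl)c1c(Cl)cc(Cl)cc1Cl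
Why: Acyl substitution of the acid chloride by the triethylammonium carboxylate gives the mixed anhydride (first stage of a Yamaguchi esterification), in which the two ortho chlorines shield the aroyl carbonyl so that an alcohol later attacks only the angeloyl carbonyl.

Step 17
Reactants: 24 C10 aldehyde; 26 angelic 2,4,6-trichlorobenzoic anhydride
Product: 27 6-O-angeloyl C10 aldehyde (closure precursor; 2α-OPMB; 4α-OH; 6S-angelate; Z-iodoalkene)
Conditions: 26 (toluene solution, 1.5 equiv), Et3N, toluene, 80 °C
Reagents that add atoms: none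
Why: Yamaguchi-type esterification through the mixed anhydride without DMAP acylates the only secondary hydroxyl (C6), the tertiary C4 hydroxyl and the non-enolisable aldehyde being inert, and the absence of a nucleophilic catalyst avoids Z-to-E isomerisation of the angelate.

Step 18
Reactants: 27 6-O-angeloyl C10 aldehyde
Product: 29 hydroazulene 6-angelate (2α-OPMB; 4α-OH; 6β-O-angeloyl; 10β-OH; C8=C9), via alkenylchromium dichloride 28 (not isolated)
Conditions: CrCl2 (10 equiv), NiCl2 (0.1 equiv), degassed DMSO, 0.005 M, rt
Reagents that add atoms: none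
Why: CrCl2 reduces NiCl2 to zerovalent nickel, which inserts into the C9–I bond with retention of the Z geometry and hands the alkenyl group to trivalent chromium; the alkenylchromium species 28 then adds to the C10 aldehyde and aqueous work-up releases the alcohol. The closest known reaction type is the intramolecular Nozaki–Hiyama–Kishi coupling of a Z alkenyl iodide with an aldehyde to give a cycloalkenol. Ring B closes by a 7-exo-trig carbonyl addition in which C9 attacks C10. The new stereocentre C10 is set by the aldehyde rotamer: the tether from the α-oriented C6 forces C9 to approach between C5 and the angular methyl, and the chromium-bound oxygen should then take the sector next to H-5 on the β face instead of the sector next to the angular methyl and the α-oriented C2 ether oxygen, which places the new hydroxyl β, anti to the C1 methyl (10R). The step needs chemoselectivity (the aldehyde has no α-hydrogen and the reagent is neither basic nor reactive towards esters, so the free C4 hydroxyl, the PMB ether and the C6 angelate are tolerated), a Z iodoalkene so that C7 and C10 are cis on the C8=C9 bond (fixed in step 6), and high dilution against dimerisation. DMSO as donor solvent saturates chromium and keeps the C2 ether from chelating, which would favour the other rotamer.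

Step 19
Reactants: 29 hydroazulene 6-angelate; 26 angelic 2,4,6-trichlorobenzoic anhydride
Product: 30 6,10-bis-angelate 2α-PMB ether
Conditions: 26 (toluene solution, 2 equiv), Et3N, toluene, 80 °C
Reagents that add atoms: none
Why: Yamaguchi-type esterification through the mixed anhydride without DMAP acylates the remaining secondary hydroxyl, the hindered allylic C10 alcohol, while the tertiary C4 hydroxyl does not react and both angelates keep their Z geometry.

Step 20
Reactants: 30 bis-angelate PMB ether
Product: 31 CNP0249167.2 (target)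
Conditions: DDQ, CH2Cl2/pH 7 buffer (10:1), 0 °C to rt
Reagents that add atoms: none
Why: Oxidative cleavage of the 4-methoxybenzyl ether by DDQ (hydride abstraction, then hydrolysis of the oxocarbenium ion) under buffered conditions frees the C2 hydroxyl without touching the two angelates.

**Compound list**

1 | (R)-4-(tert-butyldimethylsilyloxy)cyclopent-2-en-1-one | CC(C)(C)[Si](C)(C)O[C@@H]1CC(=O)C=C1 | starting material
2 | (R)-4-(tert-butyldimethylsilyloxy)-2-iodocyclopent-2-en-1-one | CC(C)(C)[Si](C)(C)O[C@@H]1CC(=O)C(I)=C1 | intermediate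
3 | (R)-4-(tert-butyldimethylsilyloxy)-2-methylcyclopent-2-en-1-one | CC(C)(C)[Si](C)(C)O[C@@H]1CC(=O)C(C)=C1 | intermediate
4 | 1,3-dithiane | C1CSCSC1 | starting material
5 | 2-lithio-1,3-dithiane | [Li]C1SCCCS1 | intermediate
6 | lithium enolate of the 1,4-adduct (C1=C2 enolate; 5α-dithianyl; 4β-OTBS) | [Li]OC1=C(C)[C@@H](C2SCCCS2)[C@H](O[Si](C)(C)C(C)(C)C)C1 | intermediate
7 | 1β-(hydroxymethyl)-1α-methyl-5α-(1,3-dithian-2-yl)-4β-(tert-butyldimethylsilyloxy)cyclopentan-2-one | OC[C@@]1(C)C(=O)C[C@@H](O[Si](C)(C)C(C)(C)C)[C@@H]1C2SCCCS2 | intermediate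
8 | 2α-alcohol of 7 (diol) | OC[C@@]1(C)[C@H](O)C[C@@H](O[Si](C)(C)C(C)(C)C)[C@@H]1C2SCCCS2 | intermediate
9 | O2,O10-(4-methoxybenzylidene) acetal of 8 | COc1ccc(cc1)[C@H]2OC[C@@]3(C)[C@H](O2)C[C@@H](O[Si](C)(C)C(C)(C)C)[C@@H]3C4SCCCS4 | intermediate
10 | propargyl alcohol | C#CCO | starting material
11 | (Z)-alkenylmagnesium bromide alkoxide | Br[Mg]OC/C(C)=C\[Mg]Br | intermediate
12 | (Z)-3-iodo-2-methylprop-2-en-1-ol | OC/C(C)=C\I | intermediate
13 | (Z)-3-bromo-1-iodo-2-methylprop-1-ene | BrC/C(C)=C\I | intermediate
14 | 9 lithiated at the dithiane carbon | COc1ccc(cc1)[C@H]2OC[C@@]3(C)[C@H](O2)C[C@@H](O[Si](C)(C)C(C)(C)C)[C@@H]3C4([Li])SCCCS4 | intermediate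
15 | 9 alkylated at C6 with the (Z)-3-iodo-2-methylprop-2-enyl group | COc1ccc(cc1)[C@H]2OC[C@@]3(C)[C@H](O2)C[C@@H](O[Si](C)(C)C(C)(C)C)[C@@H]3C4(C/C(C)=C\I)SCCCS4 | intermediate
16 | 4β-alcohol from 15 | COc1ccc(cc1)[C@H]2OC[C@@]3(C)[C@H](O2)C[C@@H](O)[C@@H]3C4(C/C(C)=C\I)SCCCS4 | intermediate
17 | C4 ketone | COc1ccc(cc1)[C@H]2OC[C@@]3(C)[C@H](O2)CC(=O)[C@@H]3C4(C/C(C)=C\I)SCCCS4 | intermediate
18 | isopropylmagnesium chloride | CC(C)[Mg]Cl | starting material
19 | isopropylcerium dichloride | CC(C)[Ce](Cl)Cl | intermediate
20 | 4α-hydroxy-4β-isopropyl tertiary alcohol | COc1ccc(cc1)[C@H]2OC[C@@]3(C)[C@H](O2)C[C@@](O)(C(C)C)[C@@H]3C4(C/C(C)=C\I)SCCCS4 | intermediate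
21 | C6 ketone (β-hydroxy ketone) | COc1ccc(cc1)[C@H]2OC[C@@]3(C)[C@H](O2)C[C@@](O)(C(C)C)[C@@H]3C(=O)C/C(C)=C\I | intermediate
22 | (6S)-alcohol | COc1ccc(cc1)[C@H]2OC[C@@]3(C)[C@H](O2)C[C@@](O)(C(C)C)[C@@H]3[C@@H](O)C/C(C)=C\I | intermediate
23 | triol with C10 primary alcohol and 2α-OPMB | OC[C@@]1(C)[C@H](OCc2ccc(OC)cc2)C[C@@](O)(C(C)C)[C@@H]1[C@@H](O)C/C(C)=C\I | intermediate
24 | C10 aldehyde with free C6 hydroxyl | O=C[C@@]1(C)[C@H](OCc2ccc(OC)cc2)C[C@@](O)(C(C)C)[C@@H]1[C@@H](O)C/C(C)=C\I | intermediate
25 | angelic acid | C/C=C(/C)C(=O)O | starting material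
26 | angelic 2,4,6-trichlorobenzoic anhydride | C/C=C(/C)C(=O)OC(=O)c1c(Cl)cc(Cl)cc1Cl | intermediate
27 | 6-O-angeloyl C10 aldehyde with Z alkenyl iodide side chain (closure precursor) | O=C[C@@]1(C)[C@H](OCc2ccc(OC)cc2)C[C@@](O)(C(C)C)[C@@H]1[C@@H](OC(=O)/C(C)=C\C)C/C(C)=C\I | intermediate
28 | alkenylchromium dichloride | O=C[C@@]1(C)[C@H](OCc2ccc(OC)cc2)C[C@@](O)(C(C)C)[C@@H]1[C@@H](OC(=O)/C(C)=C\C)C/C(C)=C\[Cr](Cl)Cl | intermediate
29 | hydroazulene 6-angelate (2α-OPMB; 4α-OH; 10β-OH) | C/C=C(/C)C(=O)O[C@H]1CC(C)=C[C@@H](O)[C@@]2(C)[C@H](OCc3ccc(OC)cc3)C[C@@](O)(C(C)C)[C@H]12 | intermediate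
30 | 6,10-bis-angelate 2α-PMB ether | C/C=C(/C)C(=O)O[C@H]1CC(C)=C[C@@H](OC(=O)/C(C)=C\C)[C@@]2(C)[C@H](OCc3ccc(OC)cc3)C[C@@](O)(C(C)C)[C@H]12 | intermediate
31 | CNP0249167.2 | C/C=C(/C)C(=O)O[C@H]1CC(C)=C[C@@H](OC(=O)/C(C)=C\C)[C@@]2(C)[C@H](O)C[C@@](O)(C(C)C)[C@H]12 | target

**Step count and risks**

Total: 20 steps. Longest linear sequence: 17 steps (1 to 31 through steps 1–5, 8–15 and 17–20); steps 6 and 7 make bromide 13 and step 16 makes anhydride 26.

Step 18, poor facial selectivity at C10. The chromium-bound carbonyl oxygen may take the α sector, or the C2 ether may chelate, so that the closure delivers the 10α-alcohol. The fallback sets out from 27 and sets C10 by a hydroxyl-directed reduction instead of by the ring closure. The closure is run unchanged and the 10-epi alcohol F1, alone or mixed with 29, is oxidised with Dess–Martin periodinane (the C10 hydroxyl is the only oxidisable one) to the ring B enone F2. DDQ then frees the C2 hydroxyl to give the hydroxy enone F3. Me4NBH(OAc)3 should deliver hydride from the α-oriented C2 oxygen to the α face of C10 and give the 10β-alcohol F4. Its allylic C10 hydroxyl is then esterified with one equivalent of 26; the C2 hydroxyl, cis to the angular methyl and hydrogen-bonded to the C4 hydroxyl, is expected to be the slower one. The fallback returns to the route at 31.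

Step 13, substrate bias overriding catalyst control. Hydride delivery through the boron-bound C4 oxygen, or the inherent facial preference of the hindered ketone, may give the 6R alcohol. The fallback sets out from 20 and postpones the C6 reduction until ring B is closed. With the dithiane kept, the acetal is opened with iBu2AlH to the primary alcohol F5, which is oxidised (SO3·pyridine, DMSO) to the aldehyde F6 and unmasked (MeI, CaCO3) to the keto aldehyde F7. Closure with CrCl2/NiCl2 as in step 18 (the alkenylchromium adds to the aldehyde, not to the ketone) gives the hydroazulene hydroxy ketone F8. In this rigid bicycle Me4NBH(OAc)3 should deliver hydride from the α-oriented C4 hydroxyl to the α face of C6 and give the 6β,10β-diol F9. Both secondary hydroxyls are then esterified with 26 (one equivalent for each hydroxyl, Et3N, toluene, 80 °C). The fallback returns at 30.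

Step 3, competing 1,2-addition or loss of silanolate. The lithiodithiane may add to the carbonyl, or deprotonate the enone with loss of the silyloxy group, instead of adding 1,4. The fallback sets out from 3 and brings in C6 as a vinyl group. A vinyl cuprate (vinylmagnesium bromide, CuBr·SMe2, THF, −78 °C) adds anti to the silyloxy group and the enolate is trapped with formaldehyde to give the vinyl hydroxymethyl ketone F10. Me4NBH(OAc)3 gives the vinyl diol F11, ozonolysis (O3, then PPh3) the aldehyde F12, and propane-1,3-dithiol with MgBr2·OEt2 the dithiane. The fallback returns at 8.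

Further compounds

F1 | step 18 | 10-epimer of 29 (10α-hydroxyl; 6-O-angeloyl) | C/C=C(/C)C(=O)O[C@H]1CC(C)=C[C@H](O)[C@@]2(C)[C@H](OCc3ccc(OC)cc3)C[C@@](O)(C(C)C)[C@H]12
F2 | step 18 | 6-O-angeloyl ring B enone (C10 ketone; 2α-OPMB) | C/C=C(/C)C(=O)O[C@H]1CC(C)=CC(=O)[C@@]2(C)[C@H](OCc3ccc(OC)cc3)C[C@@](O)(C(C)C)[C@H]12
F3 | step 18 | 6-O-angeloyl enone with free 2α-hydroxyl | C/C=C(/C)C(=O)O[C@H]1CC(C)=CC(=O)[C@@]2(C)[C@H](O)C[C@@](O)(C(C)C)[C@H]12
F4 | step 18 | 6-O-angeloyl 2α,4α,10β-triol | C/C=C(/C)C(=O)O[C@H]1CC(C)=C[C@@H](O)[C@@]2(C)[C@H](O)C[C@@](O)(C(C)C)[C@H]12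
F5 | step 13 | C10 primary alcohol with 2α-OPMB and intact dithiane | OC[C@@]1(C)[C@H](OCc2ccc(OC)cc2)C[C@@](O)(C(C)C)[C@@H]1C3(C/C(C)=C\I)SCCCS3
F6 | step 13 | C10 aldehyde with intact dithiane | O=C[C@@]1(C)[C@H](OCc2ccc(OC)cc2)C[C@@](O)(C(C)C)[C@@H]1C3(C/C(C)=C\I)SCCCS3
F7 | step 13 | keto aldehyde (C6 ketone; C10 aldehyde) | O=C[C@@]1(C)[C@H](OCc2ccc(OC)cc2)C[C@@](O)(C(C)C)[C@@H]1C(=O)C/C(C)=C\I
F8 | step 13 | hydroazulene hydroxy ketone (C6 ketone; 10β-OH) | O=C1CC(C)=C[C@@H](O)[C@@]2(C)[C@H](OCc3ccc(OC)cc3)C[C@@](O)(C(C)C)[C@H]12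
F9 | step 13 | hydroazulene 6β,10β-diol (2α-OPMB; 4α-OH) | O[C@H]1CC(C)=C[C@@H](O)[C@@]2(C)[C@H](OCc3ccc(OC)cc3)C[C@@](O)(C(C)C)[C@H]12
F10 | step 3 | 1β-(hydroxymethyl)-1α-methyl-5α-vinyl-4β-(tert-butyldimethylsilyloxy)cyclopentan-2-one | OC[C@@]1(C)C(=O)C[C@@H](O[Si](C)(C)C(C)(C)C)[C@@H]1C=C
F11 | step 3 | 2α-alcohol of F10 (vinyl diol) | OC[C@@]1(C)[C@H](O)C[C@@H](O[Si](C)(C)C(C)(C)C)[C@@H]1C=C
F12 | step 3 | C6 aldehyde diol | OC[C@@]1(C)[C@H](O)C[C@@H](O[Si](C)(C)C(C)(C)C)[C@@H]1C=O
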